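## The problem

The target 12 is the meso, all-cis isomer of 2,5-bis(4-hydroxy-3,5-dimethoxyphenyl)-3,4-bis(hydroxymethyl)tetrahydrofuran: a single oxolane ring carries four contiguous stereocentres, C2 to C5, with both aryl groups and both hydroxymethyl groups on one face. A mirror plane runs through O1 and the midpoint of C3–C4, so only relative configuration has to be controlled. The all-cis array is the most crowded diastereomer and cannot be reached by equilibration, so it has to be fixed kinetically, and a centre set wrongly cannot be corrected through its neighbours. Four hydrogens are most surely placed on one face by delivering them to a flat precursor, which sets all four centres in one event. C2 and C5 are benzylic ether carbons para to an oxygen substituent: acid ionizes them, a free phenoxide can open them through a quinone methide, and palladium under hydrogen cleaves them. The end-game therefore has to stay near neutral, and the oxidation-prone phenols should travel protected and be unmasked last. The enabling feature is constitutional: the halves aryl–C2–C3–CH2O and aryl–C5–C4–CH2O are identical, joined through C3–C4 and bridged by O1 at the aryl-bearing carbons. Each half has the skeleton of a 3-arylpropargyl unit; with one CH2O carbon raised to the carboxyl level the two can be tied as an ester, giving a 1,6-diyne that can take up one oxygen atom and close to the furan.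

## Retrosynthesis

**12 from 11.** The two phenolic O–H bonds of 12 are traced back to triisopropylsilyl ethers in the meso diol 11. Benzyl ethers would need palladium and hydrogen at the end, which threatens the C2–O and C5–O bonds, and their unhindered phenyl rings would bind the ruthenium catalyst of the key step and be saturated on rhodium. Acetal protection would need acid, which epimerizes the all-cis ring. A hindered silyl ether leaves with buffered fluoride. The forward step must not disturb the four stereocentres.

**11 from 10.** The two hydroxymethyl groups of 11 are tied back into one γ-lactone, giving the cis-fused bicyclic lactone 10. No skeletal bond is cut. The lactone holds one carbon at the acid level and the other at the alcohol level, which is what an ester tether supplies, and it locks C3 and C4 cis. The forward step is a hydride reduction that must not eliminate the ring oxygen β to the carbonyl.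

**10 from 9.** Four C–H bonds are removed, leading to the flat, achiral furan-fused lactone 9. All four stereocentres disappear at once. No stepwise construction sets four cis hydrogens as directly. The forward hydrogenation must add two molecules of hydrogen to one face without hydrogenolysis of benzylic C–O bonds and without saturating the aryl rings.

**9 from 8 (key disconnection).** Three bonds are cut: C3a–C6a (C3–C4 of the target) and both bonds of the furan oxygen, O5–C4 and O5–C6 (O1–C2 and O1–C5 of the target). This opens the furan and the lactone ring together and leaves the acyclic, achiral diyne ester 8. The neighbouring cut, through the two C–O bonds only, would leave a 1,4-diketone whose central C–C bond still has to be made; it is kept as a fallback. Cutting the aryl–furan bonds would discard the symmetry. The forward reaction needs an oxygen-atom donor and a catalyst that couples the two alkynes at their tether-side carbons. The tether fixes the regiochemistry, so the demand is chemoselectivity against alkyne trimerization and against thermal cycloaddition of the diyne.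

**8 from 5 and 7.** The ester C–O bond is cut, giving propargylic alcohol 5 and arylpropiolic acid 7, which share one aryl alkyne skeleton. The coupling has to be mild, because activated arylpropiolic acids cyclize through their anhydrides.

**7 from 5 via 6.** No skeletal bond is cut: the carboxyl group of 7 is traced to the hydroxymethyl group of 5, through ynal 6, which is not isolated. Both halves of 8 then descend from one batch of a single propargylic alcohol, which is divided, and the acetylide chemistry is run only once. The neighbouring option, a separate carboxylation of the acetylide with carbon dioxide, is equally short for the acid but repeats the cryogenic organolithium operation; it is kept as a fallback. The forward oxidation has to raise a propargylic alcohol by two levels without touching the electron-rich ring, the silyl ether or the triple bond, and without heating the acid.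

**5 from 3 via 4, 3 from 2, 2 from 1.** In 5 the bond between the alkyne terminus and the CH2OH carbon is cut, giving lithium acetylide 4 and formaldehyde. Acetylide 4 is generated from dibromoalkene 3 (Corey–Fuchs sequence), which avoids the basic methanol of a diazophosphonate homologation and the isolation of a terminal alkyne. Dibromoalkene 3 comes from silyl-protected aldehyde 2 by one-carbon olefination, and 2 from commercial syringaldehyde 1 by silylation. Every skeletal carbon of 12 thus comes from 1 and two one-carbon reagents.

## Roads not taken

**Alternative 1:** The cut is at the C2–aryl and C5–aryl bonds. The cis bis(8-aminoquinoline) amide A1 would be arylated twice with 2-(benzyloxy)-5-iodo-1,3-dimethoxybenzene A2 under Pd(OAc)2 and AgOAc. Each amide steers palladium to the neighbouring O–CH2 group, and the product would be the all-cis diamide A3.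
- Merits: the palladacycle places each aryl group cis to its directing group, the cis-3,4 relation is carried in from A1, no furan has to be hydrogenated, and the two aryl groups could differ. Arylation next to oxygen in a tetrahydrofuran-3-carboxamide is a demonstrated reaction.
- Weak points: two bidentate groups on adjacent carbons can hold palladium in an unproductive bis-chelate, and the second arylation meets a face already carrying one aryl group. C3 and C4 of A3 are α-carbonyl methines in an all-cis array and can epimerize to the trans series under hot carboxylate conditions. Two hindered secondary amides must then be taken to CH2OH through N-activation and reductive cleavage, where the same epimerization threatens. Silver is used in stoichiometric amount.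
- Comparison: for C2 and C5 this road is at least as predictable as a furan hydrogenation, and it carries no risk of arene saturation or ring hydrogenolysis. The chosen plan sets against this that it needs no auxiliary, draws the whole skeleton from one aldehyde, and never exposes an epimerizable α-carbonyl centre: in 10 that centre is locked by the ring fusion.

**Alternative 2:** The cut is at the bond between C3 and its hydroxymethyl carbon, together with C2–H. The cis-2,3-dihydrofuran A4, carrying the C4 hydroxymethyl group as a (bromomethyl)dimethylsilyl ether, would be treated with Bu3SnH. The silylmethyl radical adds 6-exo to C3 of the aryl enol ether, the benzylic C2 radical takes hydrogen on the convex face, and the cis-fused oxasilinane A5 results. Tamao oxidation would then release the second hydroxymethyl group.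
- Merits: the tether passes the C4 configuration to C3 reliably, radical conditions are neutral toward the benzylic ethers, and unsymmetrical analogues would be accessible.
- Weak points: A4 already holds two of the four stereocentres, which must be made first, and it contains an acid-labile, electron-rich aryl enol ether. A 6-exo closure onto a trisubstituted alkene is slow enough for direct reduction of the radical to compete. The C2 configuration rests on hydrogen transfer to a planar benzylic radical. Tin is stoichiometric and the sequence is long and linear, with no use of the symmetry.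
- Comparison: this road is better in that no aromatic ring has to survive a hydrogenation catalyst and each centre comes from a well-understood substrate-controlled event. The chosen plan sets four centres in one operation and reaches the ring in far fewer steps from a single building block.

**Alternative 3:** The cuts are O1–C5 and C2–C3. The trans donor–acceptor cyclopropane A6 and 4-(benzyloxy)-3,5-dimethoxybenzaldehyde A7 would combine under Sn(OTf)2 in a (3+2) annulation to give the tetrahydrofuran A8 with the C2, C4 and C5 substituents cis.
- Merits: the step is convergent and catalytic and closes the ring near room temperature. The 2,5-cis outcome with aryl aldehydes and the inversion at the donor carbon are well established.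
- Weak points: C3 emerges as a quaternary malonate carbon. One ester has to be removed and the other kept on the face shared with both neighbours, but dealkoxycarbonylation passes through an enolate and thermodynamics favour the trans ester. The fourth centre is therefore the one this road cannot guarantee. The very electron-rich donor aryl group also makes A6 prone to open to a zwitterion, which erodes stereospecificity, and A6 needs its own stereodefined synthesis.
- Comparison: for the ring construction itself this road is milder, and arguably more reliable, than a ruthenium cyclization above 100 °C. The chosen plan sets against this that C3 and C4 are created in the same event as C2 and C5, so no centre has to be installed afterwards against a thermodynamic bias.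

Key step: step 6

## Route

Remark: 12 is a meso compound, so only relative configuration is controlled; the chiral intermediate 10 is formed as a racemate and is drawn as one enantiomer.

Step 1
Reactants: 1 4-hydroxy-3,5-dimethoxybenzaldehyde (syringaldehyde)
Product: 2 3,5-dimethoxy-4-(triisopropylsilyloxy)benzaldehyde
Conditions: TIPSCl, imidazole, DMAP (cat.), DMF, rt
Reagents that add atoms: chlorotriisopropylsilane, CC(C)[Si](Cl)(C(C)C)C(C)C
Why: Imidazole-promoted silylation of a phenol; the para-formyl group makes the hindered 2,6-dimethoxyphenol acidic enough to react, and the bulky silyl ether should withstand n-BuLi at −78 °C, hot DMF and LiAlH4 yet leave with fluoride.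

Step 2
Reactants: 2 3,5-dimethoxy-4-(triisopropylsilyloxy)benzaldehyde
Product: 3 [4-(2,2-dibromoethenyl)-2,6-dimethoxyphenoxy]triisopropylsilane
Conditions: CBr4, PPh3, Zn, CH2Cl2, 0 °C to rt
Reagents that add atoms: carbon tetrabromide, BrC(Br)(Br)Br
Why: Corey–Fuchs dibromo-olefination, a Wittig reaction of the aldehyde with Ph3P=CBr2 made in the flask from CBr4, PPh3 and Zn; the neutral conditions leave the aryl silyl ether untouched.

Step 3
Reactants: 3 [4-(2,2-dibromoethenyl)-2,6-dimethoxyphenoxy]triisopropylsilane
Product: 5 3-[3,5-dimethoxy-4-(triisopropylsilyloxy)phenyl]prop-2-yn-1-ol, via lithium arylacetylide 4 (not isolated)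
Conditions: n-BuLi (2.1 equiv), THF, −78 °C; then (CH2O)n, −78 °C to rt; H2O
Reagents that add atoms: formaldehyde (used as paraformaldehyde), C=O
Why: Second stage of the Corey–Fuchs sequence: bromine–lithium exchange and 1,2-shift (Fritsch–Buttenberg–Wiechell rearrangement) give the alkyne, which the second equivalent of n-BuLi converts to acetylide 4; addition of 4 to formaldehyde gives the propargylic alcohol without isolation of a terminal alkyne.

Step 4
Reactants: 5 3-[3,5-dimethoxy-4-(triisopropylsilyloxy)phenyl]prop-2-yn-1-ol
Product: 7 3-[3,5-dimethoxy-4-(triisopropylsilyloxy)phenyl]prop-2-ynoic acid, via arylpropynal 6 (not isolated)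
Conditions: TEMPO (cat.), PhI(OAc)2 (2.2 equiv), MeCN–H2O (1:1), 0 °C to rt
Reagents that add atoms: water, O
Why: Nitroxyl-catalysed oxidation of a primary alcohol to the carboxylic acid (TEMPO with PhI(OAc)2 in aqueous acetonitrile), applied to the portion of 5 destined for the acyl half: the oxoammonium ion gives ynal 6, whose electron-poor carbonyl hydrates readily and is oxidized a second time. The weakly acidic, chlorine-free medium at or below room temperature should spare the aryl silyl ether, the triple bond and the electron-rich ring, and the acid is never heated because arylpropiolic acids decarboxylate.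

Step 5
Reactants: 5 3-[3,5-dimethoxy-4-(triisopropylsilyloxy)phenyl]prop-2-yn-1-ol; 7 3-[3,5-dimethoxy-4-(triisopropylsilyloxy)phenyl]prop-2-ynoic acid
Product: 8 3-[3,5-dimethoxy-4-(triisopropylsilyloxy)phenyl]prop-2-yn-1-yl 3-[3,5-dimethoxy-4-(triisopropylsilyloxy)phenyl]prop-2-ynoate
Conditions: DCC, DMAP (cat.), CH2Cl2, −20 to 0 °C
Reagents that add atoms: none
Why: Steglich esterification (carbodiimide activation, DMAP acyl transfer); acid and alcohol are premixed and DCC is added cold so that the alcohol intercepts the O-acylisourea before the symmetrical anhydride can form.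

Step 6
Reactants: 8 3-[3,5-dimethoxy-4-(triisopropylsilyloxy)phenyl]prop-2-yn-1-yl 3-[3,5-dimethoxy-4-(triisopropylsilyloxy)phenyl]prop-2-ynoate
Product: 9 4,6-bis[3,5-dimethoxy-4-(triisopropylsilyloxy)phenyl]-1H,3H-furo[3,4-c]furan-1-one
Conditions: [CpRu(MeCN)3]PF6 (10 mol%), DMSO (10 equiv), DMF, 110–120 °C, 8 added slowly
Reagents that add atoms: dimethyl sulfoxide, CS(C)=O
Why: Transfer-oxygenative (2+2+1) cyclization of an aryl-terminated 1,6-diyne with DMSO under the cationic divalent ruthenium complex [CpRu(MeCN)3]PF6 is the closest known reaction type; 8 belongs to that substrate class, and the ester in the three-atom tether is the only untested variable. After loss of acetonitrile the CpRu cation binds both alkynes, and oxidative cyclization joins their tether-side carbons (C3a–C6a) to a ruthenacyclopentatriene whose two aryl-bearing carbons are carbene-like and stabilized by the electron-rich aryl groups. This cyclometallation closes the lactone ring: a five-membered ring formed by C–C coupling inside the metallacycle, the only mode the three-atom tether allows. DMSO then attacks one carbene carbon through oxygen and leaves as Me2S, and the resulting aryl ketone oxygen bonds to the second carbene carbon (C–O reductive elimination from an oxaruthenacycle), which closes the furan ring with oxygen as the one-atom component and returns the catalyst. No stereocentre is formed, and regiochemistry is not an issue because the tether dictates which alkyne carbons couple. The selectivity required is chemoselectivity: oxygen transfer has to outrun (2+2+2) cyclotrimerization with a second diyne and the thermal intramolecular dehydro-Diels–Alder reaction of the arylpropargyl arylpropiolate onto an aryl ortho position. Excess DMSO, slow addition of 8 into the hot catalyst solution and a temperature below that at which the uncatalysed cycloaddition is fast are meant to secure it. The hindered, tetrasubstituted silyloxyarenes offer no unhindered arene that could bind the CpRu cation in η6 fashion and take it out of the cycle.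

Step 7
Reactants: 9 4,6-bis[3,5-dimethoxy-4-(triisopropylsilyloxy)phenyl]-1H,3H-furo[3,4-c]furan-1-one
Product: 10 rac-(3aR,4R,6S,6aR)-4,6-bis[3,5-dimethoxy-4-(triisopropylsilyloxy)phenyl]tetrahydro-1H,3H-furo[3,4-c]furan-1-one (all four ring hydrogens on one face)
Conditions: H2 (30 bar), 5% Rh/Al2O3, EtOAc, rt
Reagents that add atoms: none
Why: Heterogeneous syn hydrogenation of a furan: the flat bicyclic furan adsorbs on one face and both molecules of H2 are delivered to it; the 5,5-ring fusion can only be cis, and once the first alkene is reduced the second is hydrogenated from the face already carrying hydrogen, away from the aryl group, so all four hydrogens end up cis. Rh/Al2O3 is chosen because it saturates furans while cleaving benzylic C–O bonds far less than palladium, and the silyl ethers and the hindered arenes should be inert.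

Step 8
Reactants: 10 rac-(3aR,4R,6S,6aR)-4,6-bis[3,5-dimethoxy-4-(triisopropylsilyloxy)phenyl]tetrahydro-1H,3H-furo[3,4-c]furan-1-one
Product: 11 {(2R,3R,4S,5S)-2,5-bis[3,5-dimethoxy-4-(triisopropylsilyloxy)phenyl]tetrahydrofuran-3,4-diyl}dimethanol (meso, all-cis)
Conditions: LiAlH4, THF, 0 °C; aq. potassium sodium tartrate
Reagents that add atoms: none
Why: LiAlH4 reduction of a lactone to a 1,4-diol; hydride addition to the carbonyl at 0 °C is far faster than enolization, so the ring oxygen β to the carbonyl is not eliminated, no stereocentre is touched, and the product regains the mirror plane.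

Step 9
Reactants: 11 {(2R,3R,4S,5S)-2,5-bis[3,5-dimethoxy-4-(triisopropylsilyloxy)phenyl]tetrahydrofuran-3,4-diyl}dimethanol
Product: 12 [(2R,3R,4S,5S)-2,5-bis(4-hydroxy-3,5-dimethoxyphenyl)tetrahydrofuran-3,4-diyl]dimethanol (meso, all-cis; CNP0170897.3)
Conditions: Bu4NF, AcOH, THF, 0 °C to rt
Reagents that add atoms: none
Why: Fluoride cleavage of aryl silyl ethers; acetic acid buffers the phenoxide so that the para-oxybenzylic C2–O and C5–O bonds are not opened through a quinone methide, and the four stereocentres are carried over unchanged.

## Compound list

1 | 4-hydroxy-3,5-dimethoxybenzaldehyde (syringaldehyde) | COc1cc(C=O)cc(OC)c1O | starting material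
2 | 3,5-dimethoxy-4-(triisopropylsilyloxy)benzaldehyde | COc1cc(C=O)cc(OC)c1O[Si](C(C)C)(C(C)C)C(C)C | intermediate
3 | [4-(2,2-dibromoethenyl)-2,6-dimethoxyphenoxy]triisopropylsilane | COc1cc(C=C(Br)Br)cc(OC)c1O[Si](C(C)C)(C(C)C)C(C)C | intermediate
4 | lithium [3,5-dimethoxy-4-(triisopropylsilyloxy)phenyl]acetylide (not isolated) | [Li]C#Cc1cc(OC)c(O[Si](C(C)C)(C(C)C)C(C)C)c(OC)c1 | intermediate
5 | 3-[3,5-dimethoxy-4-(triisopropylsilyloxy)phenyl]prop-2-yn-1-ol | OCC#Cc1cc(OC)c(O[Si](C(C)C)(C(C)C)C(C)C)c(OC)c1 | intermediate
6 | 3-[3,5-dimethoxy-4-(triisopropylsilyloxy)phenyl]prop-2-ynal (not isolated) | O=CC#Cc1cc(OC)c(O[Si](C(C)C)(C(C)C)C(C)C)c(OC)c1 | intermediate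
7 | 3-[3,5-dimethoxy-4-(triisopropylsilyloxy)phenyl]prop-2-ynoic acid | OC(=O)C#Cc1cc(OC)c(O[Si](C(C)C)(C(C)C)C(C)C)c(OC)c1 | intermediate
8 | 3-[3,5-dimethoxy-4-(triisopropylsilyloxy)phenyl]prop-2-yn-1-yl 3-[3,5-dimethoxy-4-(triisopropylsilyloxy)phenyl]prop-2-ynoate | O=C(OCC#Cc1cc(OC)c(O[Si](C(C)C)(C(C)C)C(C)C)c(OC)c1)C#Cc1cc(OC)c(O[Si](C(C)C)(C(C)C)C(C)C)c(OC)c1 | intermediate
9 | 4,6-bis[3,5-dimethoxy-4-(triisopropylsilyloxy)phenyl]-1H,3H-furo[3,4-c]furan-1-one | O=C1OCc2c(-c3cc(OC)c(O[Si](C(C)C)(C(C)C)C(C)C)c(OC)c3)oc(-c3cc(OC)c(O[Si](C(C)C)(C(C)C)C(C)C)c(OC)c3)c12 | intermediate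
10 | rac-(3aR,4R,6S,6aR)-4,6-bis[3,5-dimethoxy-4-(triisopropylsilyloxy)phenyl]tetrahydro-1H,3H-furo[3,4-c]furan-1-one (all-cis, racemate, one enantiomer drawn) | COc1cc([C@H]2O[C@@H](c3cc(OC)c(O[Si](C(C)C)(C(C)C)C(C)C)c(OC)c3)[C@H]3COC(=O)[C@@H]23)cc(OC)c1O[Si](C(C)C)(C(C)C)C(C)C | intermediate
11 | {(2R,3R,4S,5S)-2,5-bis[3,5-dimethoxy-4-(triisopropylsilyloxy)phenyl]tetrahydrofuran-3,4-diyl}dimethanol (meso, all-cis) | COc1cc([C@H]2O[C@@H](c3cc(OC)c(O[Si](C(C)C)(C(C)C)C(C)C)c(OC)c3)[C@@H](CO)[C@H]2CO)cc(OC)c1O[Si](C(C)C)(C(C)C)C(C)C | intermediate
12 | [(2R,3R,4S,5S)-2,5-bis(4-hydroxy-3,5-dimethoxyphenyl)tetrahydrofuran-3,4-diyl]dimethanol (meso, all-cis) | COc1cc([C@H]2O[C@@H](c3cc(OC)c(O)c(OC)c3)[C@@H](CO)[C@H]2CO)cc(OC)c1O | target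

## Step count and risk

Total: 9 steps. Longest linear sequence: 9 steps (steps 1 to 9 in order; acid 7 is made from a portion of alcohol 5, so there is no parallel branch).

**Step 6 (key step).**
- What may go wrong: the thermal intramolecular dehydro-Diels–Alder cyclization of the arylpropargyl arylpropiolate onto an aryl ortho position may outrun catalysis at the temperature that oxygen transfer needs. The conjugated ynoate may also enter the ruthenacycle sluggishly, so that cyclotrimerization with a second diyne or catalyst deactivation by sulfur coordination takes over.
- Fallback (sets out from 2, returns at 11): the furan would be built by Paal–Knorr logic. Roskamp homologation of 2 with ethyl diazoacetate and catalytic SnCl2 should give ethyl 3-[3,5-dimethoxy-4-(triisopropylsilyloxy)phenyl]-3-oxopropanoate F1. Oxidative dimerization of its sodium enolate (NaH, then I2) should give diethyl 2,3-bis[3,5-dimethoxy-4-(triisopropylsilyloxy)benzoyl]butanedioate F2 as a diastereomer mixture that converges in the next operation. Acid-catalysed cyclodehydration (TsOH, toluene, reflux) should give diethyl 2,5-bis[3,5-dimethoxy-4-(triisopropylsilyloxy)phenyl]furan-3,4-dicarboxylate F3. Hydrogenation over Rh/Al2O3 as in step 7 should give diethyl all-cis-2,5-bis[3,5-dimethoxy-4-(triisopropylsilyloxy)phenyl]tetrahydrofuran-3,4-dicarboxylate F4, and LiAlH4 reduction of both esters rejoins the route at 11.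

**Step 7.**
- What may go wrong: stalling after the first uptake of hydrogen, because the surviving double bond is a tetrasubstituted, push–pull alkene conjugated with the lactone carbonyl. Competing saturation of the aryl rings on rhodium, or hydrogenolysis of the furylmethyl C–O bond of the lactone before the ring is saturated, are the other failure modes.
- Fallback (sets out from 9, returns at 11): the order of the two reductions is inverted, so that the hydrogenation substrate carries no conjugating carbonyl and no lactone C–O bond. LiAlH4 reduction of 9 should give {2,5-bis[3,5-dimethoxy-4-(triisopropylsilyloxy)phenyl]furan-3,4-diyl}dimethanol F5. Syn hydrogenation of this furan over Rh/Al2O3 then sets all four centres by addition to one face and gives 11 directly.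

**Step 5.**
- What may go wrong: self-condensation of the activated arylpropiolic acid to its anhydride, which cyclizes by intramolecular dehydro-Diels–Alder reaction even near room temperature, and conjugate addition of DMAP to the ynoate.
- Fallback (sets out from 5 and 7, returns at 8): the ester C–O bond is made at the alkyl carbon instead of the acyl carbon. Appel bromination of 5 (CBr4, PPh3) should give [4-(3-bromoprop-1-yn-1-yl)-2,6-dimethoxyphenoxy]triisopropylsilane F6. Alkylation of the potassium carboxylate of 7 with F6 (KHCO3, DMF, rt) then gives 8 without any acyl activation.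

**Step 4.**
- What may go wrong: incomplete second oxidation if hydration of the intermediate ynal is slow, addition of water or acetate across the activated triple bond during a prolonged reaction, or decarboxylation of the electron-rich arylpropiolic acid on work-up.
- Fallback (sets out from 3, returns at 7): the carboxyl carbon is brought in by C–C bond formation instead of oxidation. A further portion of dibromoalkene 3 is treated with n-BuLi (2.1 equiv) in THF at −78 °C as in step 3, and the lithium acetylide 4 so formed is trapped with carbon dioxide in place of formaldehyde. Cold dilute HCl then liberates acid 7 directly. No compound outside the compound list arises (F0).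

**Step 9.**
- What may go wrong: base-induced opening of the C2–O or C5–O bond through a para-quinone methide once the phenoxide is free, with loss of the all-cis configuration, and difficult separation of the polar tetraol from ammonium salts.
- Fallback (sets out from 9, returns at 12): the silyl groups are removed while C2 and C5 are still part of the furan and cannot epimerize. Bu4NF on 9 should give 4,6-bis(4-hydroxy-3,5-dimethoxyphenyl)-1H,3H-furo[3,4-c]furan-1-one F7. Hydrogenation over Rh/Al2O3 should give rac-(3aR,4R,6S,6aR)-4,6-bis(4-hydroxy-3,5-dimethoxyphenyl)tetrahydro-1H,3H-furo[3,4-c]furan-1-one F8, and LiAlH4 reduction with a near-neutral work-up gives 12.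

## Further compounds

F1 | step 6 | ethyl 3-[3,5-dimethoxy-4-(triisopropylsilyloxy)phenyl]-3-oxopropanoate | CCOC(=O)CC(=O)c1cc(OC)c(O[Si](C(C)C)(C(C)C)C(C)C)c(OC)c1
F2 | step 6 | diethyl 2,3-bis[3,5-dimethoxy-4-(triisopropylsilyloxy)benzoyl]butanedioate (diastereomer mixture) | CCOC(=O)C(C(=O)c1cc(OC)c(O[Si](C(C)C)(C(C)C)C(C)C)c(OC)c1)C(C(=O)OCC)C(=O)c1cc(OC)c(O[Si](C(C)C)(C(C)C)C(C)C)c(OC)c1
F3 | step 6 | diethyl 2,5-bis[3,5-dimethoxy-4-(triisopropylsilyloxy)phenyl]furan-3,4-dicarboxylate | CCOC(=O)c1c(-c2cc(OC)c(O[Si](C(C)C)(C(C)C)C(C)C)c(OC)c2)oc(-c2cc(OC)c(O[Si](C(C)C)(C(C)C)C(C)C)c(OC)c2)c1C(=O)OCC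
F4 | step 6 | diethyl all-cis-2,5-bis[3,5-dimethoxy-4-(triisopropylsilyloxy)phenyl]tetrahydrofuran-3,4-dicarboxylate (meso) | COc1cc([C@H]2O[C@@H](c3cc(OC)c(O[Si](C(C)C)(C(C)C)C(C)C)c(OC)c3)[C@@H](C(=O)OCC)[C@H]2C(=O)OCC)cc(OC)c1O[Si](C(C)C)(C(C)C)C(C)C
F5 | step 7 | {2,5-bis[3,5-dimethoxy-4-(triisopropylsilyloxy)phenyl]furan-3,4-diyl}dimethanol | OCc1c(-c2cc(OC)c(O[Si](C(C)C)(C(C)C)C(C)C)c(OC)c2)oc(-c2cc(OC)c(O[Si](C(C)C)(C(C)C)C(C)C)c(OC)c2)c1CO
F6 | step 5 | [4-(3-bromoprop-1-yn-1-yl)-2,6-dimethoxyphenoxy]triisopropylsilane | BrCC#Cc1cc(OC)c(O[Si](C(C)C)(C(C)C)C(C)C)c(OC)c1
F7 | step 9 | 4,6-bis(4-hydroxy-3,5-dimethoxyphenyl)-1H,3H-furo[3,4-c]furan-1-one | O=C1OCc2c(-c3cc(OC)c(O)c(OC)c3)oc(-c3cc(OC)c(O)c(OC)c3)c12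
F8 | step 9 | rac-(3aR,4R,6S,6aR)-4,6-bis(4-hydroxy-3,5-dimethoxyphenyl)tetrahydro-1H,3H-furo[3,4-c]furan-1-one (all-cis, one enantiomer drawn) | COc1cc([C@H]2O[C@@H](c3cc(OC)c(O)c(OC)c3)[C@H]3COC(=O)[C@@H]23)cc(OC)c1O
F0 | step 4 | none | none
A1 | alternative 1 | cis-N3,N4-di(quinolin-8-yl)tetrahydrofuran-3,4-dicarboxamide | O=C(Nc1cccc2cccnc12)[C@@H]1COC[C@@H]1C(=O)Nc1cccc2cccnc12
A2 | alternative 1 | 2-(benzyloxy)-5-iodo-1,3-dimethoxybenzene | COc1cc(I)cc(OC)c1OCc1ccccc1
A3 | alternative 1 | all-cis-2,5-bis[4-(benzyloxy)-3,5-dimethoxyphenyl]-N3,N4-di(quinolin-8-yl)tetrahydrofuran-3,4-dicarboxamide | COc1cc([C@H]2O[C@@H](c3cc(OC)c(OCc4ccccc4)c(OC)c3)[C@@H](C(=O)Nc3cccc4cccnc34)[C@H]2C(=O)Nc2cccc3cccnc23)cc(OC)c1OCc1ccccc1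
A4 | alternative 2 | (bromomethyl)({(2,3-cis)-2,5-bis[4-(benzyloxy)-3,5-dimethoxyphenyl]-2,3-dihydrofuran-3-yl}methoxy)dimethylsilane (racemate, one enantiomer drawn) | BrC[Si](C)(C)OC[C@H]1C=C(c2cc(OC)c(OCc3ccccc3)c(OC)c2)O[C@H]1c1cc(OC)c(OCc2ccccc2)c(OC)c1
A5 | alternative 2 | all-cis-2,5-bis[4-(benzyloxy)-3,5-dimethoxyphenyl]tetrahydrofuran with C3 and C4 bridged by CH2–Si(CH3)2–O–CH2 (cis-fused 1,2-oxasilinane; racemate, one enantiomer drawn) | COc1cc([C@H]2O[C@@H](c3cc(OC)c(OCc4ccccc4)c(OC)c3)[C@@H](CO[Si](C)(C)C5)[C@H]25)cc(OC)c1OCc1ccccc1
A6 | alternative 3 | dimethyl trans-2-[4-(benzyloxy)-3,5-dimethoxyphenyl]-3-[(benzyloxy)methyl]cyclopropane-1,1-dicarboxylate (racemate, one enantiomer drawn) | COC(=O)C1(C(=O)OC)[C@H](COCc2ccccc2)[C@H]1c1cc(OC)c(OCc2ccccc2)c(OC)c1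
A7 | alternative 3 | 4-(benzyloxy)-3,5-dimethoxybenzaldehyde | COc1cc(C=O)cc(OC)c1OCc1ccccc1
A8 | alternative 3 | dimethyl (2,4,5-cis)-2,5-bis[4-(benzyloxy)-3,5-dimethoxyphenyl]-4-[(benzyloxy)methyl]tetrahydrofuran-3,3-dicarboxylate (racemate, one enantiomer drawn) | COc1cc([C@H]2O[C@@H](c3cc(OC)c(OCc4ccccc4)c(OC)c3)[C@@H](COCc3ccccc3)C2(C(=O)OC)C(=O)OC)cc(OC)c1OCc1ccccc1
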